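## Retrosynthetic overview

1. Feature: ring C is joined to ring A through two neighbouring ring A carbons, C8a (bearing O1) and C4a (bearing the C4 carbonyl). The other neighbour of C4a is the oxygenated C5. A C4a-C8a aryne is therefore the natural ring A synthon: the C5 oxygen polarises it so that an oxygen nucleophile enters at C8a and the carbanion appears at C4a.
2. Key disconnection: O1-C8a and C4-C4a are cut together. This gives a 6-prenylated ortho-silylaryl triflate (ring A) and an anti beta-hydroxy ester that already holds ring B, C2, C3 and C4. Ring C is the only ring made; rings A and B are bought.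
3. The ester is carried as a butane-2,3-diacetal glycolate lactone. Its lithium aldol with the ring B aldehyde sets C2 and C3 (anti, R,R) under basic conditions that spare aryl MOM ethers and both chains. The lactone is a better acyl acceptor than a methyl ester, and the C3 oxygen ends as a ketal that leaves together with the MOM groups.
4. Ring A arm: phloroglucinol, two directed metalations (prenyl at C6, then silicon at C4a) and triflation. Ring B arm: 2,4-dihydroxybenzaldehyde, directed metalation and geranylation at C3'.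
5. Endgame: one acidic methanolysis removes the four MOM groups and the ketal.

Key step: step 15

Remark: the target SMILES decodes as (2R,3R), the 2,3-trans dihydroflavonol. Flavonoid numbering (O1, C2, C3, C4, C4a, C5 to C8, C8a, primed numbers in ring B) is used for every compound that maps onto it. MOM = methoxymethyl, prenyl = 3-methylbut-2-enyl, geranyl = (2E)-3,7-dimethylocta-2,6-dienyl.

## Route

Step 1
Reactants: 1 phloroglucinol
Product: 2 3,5-bis(methoxymethoxy)phenol
Conditions: MOMCl (2 equiv), iPr2NEt, DMF, 0 °C → rt; chromatography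
Reagents that add atoms: chloromethyl methyl ether (MOMCl), COCCl
Why: Williamson-type O-alkylation of the threefold symmetric triphenol with two equivalents of MOMCl should give the bis-ether as the main part of a statistical mixture, from which it is separated.

Step 2
Reactants: 2 3,5-bis(methoxymethoxy)phenol
Product: 3 [3,5-bis(methoxymethoxy)phenoxy]triisopropylsilane
Conditions: TIPSCl, imidazole, DMF, rt
Reagents that add atoms: chlorotriisopropylsilane, CC(C)[Si](Cl)(C(C)C)C(C)C
Why: Standard phenol silylation; the bulky, non-coordinating silyl ether removes the acidic proton and discourages lithiation at its own two ortho positions.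

Step 3
Reactants: 3 [3,5-bis(methoxymethoxy)phenoxy]triisopropylsilane; 4 prenyl bromide
Product: 6 [3,5-bis(methoxymethoxy)-4-prenylphenoxy]triisopropylsilane, via aryllithium 5 (not isolated)
Conditions: n-BuLi, THF, 0 °C → rt; CuBr·SMe2 (20 mol %), then 4, −30 °C → rt
Reagents that add atoms: none
Why: Directed ortho-metalation takes the C-H flanked by two coordinating MOM ethers, and allylation catalysed by monovalent copper joins the aryl carbon to the primary carbon of prenyl bromide (SN2 sense).

Step 4
Reactants: 6 [3,5-bis(methoxymethoxy)-4-prenylphenoxy]triisopropylsilane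
Product: 7 3,5-bis(methoxymethoxy)-4-prenylphenol
Conditions: Bu4NF, THF, 0 °C
Reagents that add atoms: none
Why: Fluoride desilylation of an aryl silyl ether leaves MOM ethers and the alkene untouched and frees the oxygen that will become the triflate at C8a.

Step 5
Reactants: 7 3,5-bis(methoxymethoxy)-4-prenylphenol
Product: 8 3,5-bis(methoxymethoxy)-4-prenylphenyl N-isopropylcarbamate
Conditions: iPrNCO, Et3N (cat.), CH2Cl2, rt
Reagents that add atoms: isopropyl isocyanate, CC(C)N=C=O
Why: Base-catalysed addition of the phenol to the isocyanate installs a strong metalation-directing group that can later be removed under mild base.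

Step 6
Reactants: 8 3,5-bis(methoxymethoxy)-4-prenylphenyl N-isopropylcarbamate
Product: 12 3,5-bis(methoxymethoxy)-4-prenyl-2-(trimethylsilyl)phenyl N-isopropylcarbamate, via N-silyl carbamate 9 (not isolated), via aryllithium 10 (not isolated), via bis-silyl carbamate 11 (not isolated)
Conditions: TBSOTf, TMEDA, Et2O, 0 °C → rt; n-BuLi, TMEDA, −78 °C; TMSCl, −78 °C → rt; brief aq NaHSO4 wash
Reagents that add atoms: chlorotrimethylsilane, C[Si](C)(C)Cl
Why: After transient N-silylation, carbamate-directed ortho-metalation at −78 °C takes one of the two symmetry-equivalent C-H bonds lying between the carbamate and a MOM ether, faster than any attack on the prenyl CH2, and TMSCl traps the anion while the N-Si bond falls on work-up.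

Step 7
Reactants: 12 3,5-bis(methoxymethoxy)-4-prenyl-2-(trimethylsilyl)phenyl N-isopropylcarbamate
Product: 14 3,5-bis(methoxymethoxy)-4-prenyl-2-(trimethylsilyl)phenyl trifluoromethanesulfonate, via silylphenoxide 13 (not isolated)
Conditions: DBU, Et2NH, MeCN, 40 °C; then PhNTf2, rt
Reagents that add atoms: N-phenylbis(trifluoromethanesulfonimide), O=S(=O)(C(F)(F)F)N(c1ccccc1)S(=O)(=O)C(F)(F)F
Why: E1cB cleavage of the secondary carbamate (the isocyanate is scavenged by Et2NH) and triflation of the phenoxide in the same pot is the established way to ortho-silylaryl triflates and avoids handling the desilylation-prone phenol.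

Step 8
Reactants: 15 2,4-dihydroxybenzaldehyde
Product: 16 2,4-bis(methoxymethoxy)benzaldehyde
Conditions: NaH, MOMCl, DMF, 0 °C → rt
Reagents that add atoms: chloromethyl methyl ether (MOMCl), COCCl
Why: Williamson-type O-alkylation of the bis-phenoxide; full deprotonation with NaH also brings in the hydrogen-bonded 2-hydroxyl.

Step 9
Reactants: 16 2,4-bis(methoxymethoxy)benzaldehyde
Product: 17 2-[2,4-bis(methoxymethoxy)phenyl]-1,3-dimethylimidazolidine
Conditions: MeNHCH2CH2NHMe, MgSO4, toluene, rt → 60 °C
Reagents that add atoms: N,N'-dimethylethane-1,2-diamine, CNCCNC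
Why: Acid-free condensation to a cyclic aminal masks the aldehyde against butyllithium without endangering the MOM ethers.

Step 10
Reactants: 17 2-[2,4-bis(methoxymethoxy)phenyl]-1,3-dimethylimidazolidine; 18 geranyl bromide
Product: 21 3-geranyl-2,4-bis(methoxymethoxy)benzaldehyde, via aryllithium 19 (not isolated), via geranylated aminal 20 (not isolated)
Conditions: n-BuLi, THF, 0 °C; CuBr·SMe2 (20 mol %), then 18, −30 °C → rt; 10% aq citric acid, THF, 0 °C
Reagents that add atoms: water, O
Why: Directed ortho-metalation takes the C3'-H between the two MOM ethers (cooperative direction outweighs the aminal), copper-catalysed SN2 allylation adds the chain last so that no strong base ever meets the benzylic-allylic CH2, and the aminal of this electron-rich aldehyde hydrolyses under very mild acid.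

Step 11
Reactants: 22 (S)-3-chloropropane-1,2-diol; 23 butane-2,3-dione
Product: 24 (2S,3S,5S)-5-(chloromethyl)-2,3-dimethoxy-2,3-dimethyl-1,4-dioxane
Conditions: HC(OMe)3, camphorsulfonic acid (cat.), MeOH, reflux
Reagents that add atoms: trimethyl orthoformate, COC(OC)OC (source of the two methoxy groups by way of methanol, CO)
Why: 1,2-Diacetal formation under thermodynamic control: the anomeric effect places both methoxy groups axial and the chloromethyl group sits equatorial, so the one stereocentre of 22 fixes both ketal centres as S.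

Step 12
Reactants: 24 (2S,3S,5S)-5-(chloromethyl)-2,3-dimethoxy-2,3-dimethyl-1,4-dioxane
Product: 25 (2S,3S)-2,3-dimethoxy-2,3-dimethyl-5-methylidene-1,4-dioxane
Conditions: KOtBu, THF, 0 °C → reflux
Reagents that add atoms: none
Why: E2 dehydrochlorination gives the exocyclic enol ether; the original stereocentre is erased and the chirality stays stored in the two ketal carbons.

Step 13
Reactants: 25 (2S,3S)-2,3-dimethoxy-2,3-dimethyl-5-methylidene-1,4-dioxane
Product: 26 (5S,6S)-5,6-dimethoxy-5,6-dimethyl-1,4-dioxan-2-one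
Conditions: O3, CH2Cl2, −78 °C; then Me2S
Reagents that add atoms: ozone, [O-][O+]=O
Why: Ozonolysis of the electron-rich enol ether C=C turns its ring carbon into the lactone carbonyl without touching the ketal stereocentres.

Step 14
Reactants: 26 (5S,6S)-5,6-dimethoxy-5,6-dimethyl-1,4-dioxan-2-one; 21 3-geranyl-2,4-bis(methoxymethoxy)benzaldehyde
Product: 28 (3R,5S,6S)-3-[(R)-[3-geranyl-2,4-bis(methoxymethoxy)phenyl](hydroxy)methyl]-5,6-dimethoxy-5,6-dimethyl-1,4-dioxan-2-one, via lithium enolate 27 (not isolated)
Conditions: LiN(SiMe3)2, THF, −78 °C; then 21, −78 °C; AcOH quench at −78 °C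
Reagents that add atoms: none
Why: Lithium enolate aldol through a Zimmerman-Traxler chair: the ring-locked E(O)-enolate 27 delivers the anti adduct, and the axial methoxy group on C5 of the diacetal chair blocks one enolate face so that the new C-C bond forms trans to it, which sets flavonoid C3 as R and C2 as R; the cold acidic quench prevents retro-aldol equilibration.

Step 15
Reactants: 14 3,5-bis(methoxymethoxy)-4-prenyl-2-(trimethylsilyl)phenyl trifluoromethanesulfonate; 28 anti beta-hydroxy lactone (lactone carbonyl = C4, diacetal oxygen = O on C3, free hydroxyl on C2)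
Product: 32 (2R,3R)-2-[3-geranyl-2,4-bis(methoxymethoxy)phenyl]-3-{[(2S)-2-methoxy-3-oxobutan-2-yl]oxy}-5,7-bis(methoxymethoxy)-6-prenylchroman-4-one, via aryne 29 (not isolated), via aryl anion 30 (not isolated), via hemiketal alkoxide 31 (not isolated)
Conditions: KF, 18-crown-6, 4 Å MS, THF, −20 °C → rt, slow addition of 14 (1.5 equiv)
Reagents that add atoms: none
Why: Proposed new method: fluoride attacks the silicon on C4a of 14 and triflate leaves from C8a to give aryne 29, the fluoride-hydrogen-bonded C2 hydroxyl of 28 adds to C8a (O1-C8a), and aryl anion 30, born at C4a, attacks the lactone carbonyl six atoms away (C4-C4a) in a 6-exo-trig closure of ring C, after which the expelled hemiketal alkoxide 31 sheds methoxide, which takes up the hydroxyl proton. The closest known reaction types are the fluoride-induced annulation of arynes with salicylate esters to xanthones and the O-H insertion of arynes into aliphatic alcohols under KF/18-crown-6 at low temperature; new here is an aliphatic, retro-aldol-prone beta-hydroxy ester as the two-point partner. No stereocentre is made or broken, since only the O-H bond and the acyl C-O bond of 28 are cut, so the anti pair arrives as the 2,3-trans ring. The regioselectivity needed comes from the C5 OMOM group beside C4a, whose inductive pull distorts the aryne so that C8a, flanked only by C8-H, is the more electrophilic terminus and the negative charge develops next to oxygen. Acyl capture must outrun protonation of 30, which is why the acceptor is an electron-poor lactone, the medium is aprotic and dried, and the aryne is released slowly in the cold; the same mildness keeps the concentration of free alkoxide, and with it retro-aldol cleavage, low.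

Step 16
Reactants: 32 tetra-MOM 3-O-ketal dihydroflavonol
Product: 33 (2R,3R)-2-(3-geranyl-2,4-dihydroxyphenyl)-3,5,7-trihydroxy-6-prenylchroman-4-one
Conditions: HCl (0.5 M in MeOH), 0 °C → rt
Reagents that add atoms: none
Why: Acid-catalysed transacetalisation onto methanol removes the four aryl MOM ethers and the alpha-keto ketal at or below room temperature, where trisubstituted alkenes are hardly protonated; C3 is not touched, and C2, should it open reversibly through a ring B quinone methide, recloses to the more stable 2,3-trans ring.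

## Compound list

1 | phloroglucinol | Oc1cc(O)cc(O)c1 | starting material
2 | 3,5-bis(methoxymethoxy)phenol | COCOc1cc(O)cc(OCOC)c1 | intermediate
3 | [3,5-bis(methoxymethoxy)phenoxy]triisopropylsilane | COCOc1cc(OCOC)cc(O[Si](C(C)C)(C(C)C)C(C)C)c1 | intermediate
4 | prenyl bromide | CC(C)=CCBr | starting material
5 | 4-lithio derivative of 3 (not isolated) | COCOc1cc(O[Si](C(C)C)(C(C)C)C(C)C)cc(OCOC)c1[Li] | intermediate
6 | [3,5-bis(methoxymethoxy)-4-prenylphenoxy]triisopropylsilane | CC(C)=CCc1c(OCOC)cc(O[Si](C(C)C)(C(C)C)C(C)C)cc1OCOC | intermediate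
7 | 3,5-bis(methoxymethoxy)-4-prenylphenol | CC(C)=CCc1c(OCOC)cc(O)cc1OCOC | intermediate
8 | 3,5-bis(methoxymethoxy)-4-prenylphenyl N-isopropylcarbamate | CC(C)=CCc1c(OCOC)cc(OC(=O)NC(C)C)cc1OCOC | intermediate
9 | N-(tert-butyldimethylsilyl) derivative of 8 (not isolated) | CC(C)=CCc1c(OCOC)cc(OC(=O)N(C(C)C)[Si](C)(C)C(C)(C)C)cc1OCOC | intermediate
10 | 2-lithio derivative of 9 (not isolated) | CC(C)=CCc1c(OCOC)cc(OC(=O)N(C(C)C)[Si](C)(C)C(C)(C)C)c([Li])c1OCOC | intermediate
11 | 2-(trimethylsilyl) derivative of 9 (not isolated) | CC(C)=CCc1c(OCOC)cc(OC(=O)N(C(C)C)[Si](C)(C)C(C)(C)C)c([Si](C)(C)C)c1OCOC | intermediate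
12 | 3,5-bis(methoxymethoxy)-4-prenyl-2-(trimethylsilyl)phenyl N-isopropylcarbamate | CC(C)=CCc1c(OCOC)cc(OC(=O)NC(C)C)c([Si](C)(C)C)c1OCOC | intermediate
13 | DBU-H salt of 3,5-bis(methoxymethoxy)-4-prenyl-2-(trimethylsilyl)phenoxide (not isolated) | CC(C)=CCc1c(OCOC)cc([O-])c([Si](C)(C)C)c1OCOC.C1CCC2=[NH+]CCCN2CC1 | intermediate
14 | 3,5-bis(methoxymethoxy)-4-prenyl-2-(trimethylsilyl)phenyl trifluoromethanesulfonate (ring A aryne precursor) | CC(C)=CCc1c(OCOC)cc(OS(=O)(=O)C(F)(F)F)c([Si](C)(C)C)c1OCOC | intermediate
15 | 2,4-dihydroxybenzaldehyde | O=Cc1ccc(O)cc1O | starting material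
16 | 2,4-bis(methoxymethoxy)benzaldehyde | COCOc1ccc(C=O)c(OCOC)c1 | intermediate
17 | 2-[2,4-bis(methoxymethoxy)phenyl]-1,3-dimethylimidazolidine | COCOc1ccc(C2N(C)CCN2C)c(OCOC)c1 | intermediate
18 | geranyl bromide | CC(C)=CCC/C(C)=C/CBr | starting material
19 | 3-lithio derivative of 17 (not isolated) | COCOc1ccc(C2N(C)CCN2C)c(OCOC)c1[Li] | intermediate
20 | 2-[3-geranyl-2,4-bis(methoxymethoxy)phenyl]-1,3-dimethylimidazolidine (not isolated) | CC(C)=CCC/C(C)=C/Cc1c(OCOC)ccc(C2N(C)CCN2C)c1OCOC | intermediate
21 | 3-geranyl-2,4-bis(methoxymethoxy)benzaldehyde | CC(C)=CCC/C(C)=C/Cc1c(OCOC)ccc(C=O)c1OCOC | intermediate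
22 | (S)-3-chloropropane-1,2-diol | OC[C@H](O)CCl | starting material
23 | butane-2,3-dione | CC(=O)C(C)=O | starting material
24 | (2S,3S,5S)-5-(chloromethyl)-2,3-dimethoxy-2,3-dimethyl-1,4-dioxane | ClC[C@@H]1CO[C@](C)(OC)[C@@](C)(OC)O1 | intermediate
25 | (2S,3S)-2,3-dimethoxy-2,3-dimethyl-5-methylidene-1,4-dioxane | C=C1CO[C@](C)(OC)[C@@](C)(OC)O1 | intermediate
26 | (5S,6S)-5,6-dimethoxy-5,6-dimethyl-1,4-dioxan-2-one | O=C1CO[C@](C)(OC)[C@@](C)(OC)O1 | intermediate
27 | lithium enolate of 26 (not isolated) | [Li]OC1=CO[C@](C)(OC)[C@@](C)(OC)O1 | intermediate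
28 | (3R,5S,6S)-3-[(R)-[3-geranyl-2,4-bis(methoxymethoxy)phenyl](hydroxy)methyl]-5,6-dimethoxy-5,6-dimethyl-1,4-dioxan-2-one (anti beta-hydroxy ester precursor) | CC(C)=CCC/C(C)=C/Cc1c(OCOC)ccc([C@@H](O)[C@H]2O[C@](C)(OC)[C@@](C)(OC)OC2=O)c1OCOC | intermediate
29 | 3,5-bis(methoxymethoxy)-4-prenylbenzyne, the C4a-C8a aryne (not isolated) | CC(C)=CCC1=C(OCOC)C#CC=C1OCOC | intermediate
30 | C4a aryl anion of the O1-C8a aryl ether, potassium salt (not isolated) | CC(C)=CCC/C(C)=C/Cc1c(OCOC)ccc([C@@H](Oc2cc(OCOC)c(CC=C(C)C)c(OCOC)[c-]2)[C@H]2O[C@](C)(OC)[C@@](C)(OC)OC2=O)c1OCOC.[K+] | intermediate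
31 | ring-closed chromanone carrying the opened diacetal as potassium hemiketal alkoxide (not isolated) | CC(C)=CCC/C(C)=C/Cc1c(OCOC)ccc([C@H]2Oc3cc(OCOC)c(CC=C(C)C)c(OCOC)c3C(=O)[C@@H]2O[C@](C)(OC)[C@@](C)(OC)[O-])c1OCOC.[K+] | intermediate
32 | (2R,3R)-2-[3-geranyl-2,4-bis(methoxymethoxy)phenyl]-3-{[(2S)-2-methoxy-3-oxobutan-2-yl]oxy}-5,7-bis(methoxymethoxy)-6-prenylchroman-4-one | CC(C)=CCC/C(C)=C/Cc1c(OCOC)ccc([C@H]2Oc3cc(OCOC)c(CC=C(C)C)c(OCOC)c3C(=O)[C@@H]2O[C@](C)(OC)C(C)=O)c1OCOC | intermediate
33 | (2R,3R)-2-(3-geranyl-2,4-dihydroxyphenyl)-3,5,7-trihydroxy-6-prenylchroman-4-one (CNP0166115.1) | CC(C)=CCC/C(C)=C/Cc1c(O)ccc([C@H]2Oc3cc(O)c(CC=C(C)C)c(O)c3C(=O)[C@@H]2O)c1O | target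

## Step count

- Total step count: 16
- Longest linear sequence: 9 (steps 1 to 7, then 15 and 16)

## Steps most likely to fail

**1. Step 15 (new method).**

What may go wrong:
- The aryl anion is protonated before it reaches the carbonyl.
- The transient alkoxide undergoes retro-aldol cleavage.
- The aryne is captured by the trisubstituted alkenes in ene fashion.
- The freed methoxide opens ring C.

The fallback uses known chemistry (the chalcone epoxide route to dihydroflavonols). It sets out from carbamate 8 and aldehyde 21 and comes back at target 33.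

Carbamate 8 is taken through 9 to aryllithium 10 as in step 6, but 10 is quenched with N-methoxy-N-methylacetamide. This gives 2-acetyl-3,5-bis(methoxymethoxy)-4-prenylphenyl N-isopropylcarbamate F1. Claisen-Schmidt condensation of F1 with 21 (KOH, EtOH, rt) also cleaves the carbamate and gives the 2'-hydroxychalcone F2. Its only free phenol is the future O1, so only the 6-prenyl and not the 8-prenyl ring system can form later.

Silylation (TIPSOTf, 2,6-lutidine, CH2Cl2, 0 °C) gives the 2'-O-triisopropylsilyl chalcone F3. Juliá-Colonna epoxidation (poly-L-leucine, urea-H2O2, DBU, THF) is a nucleophilic epoxidation that touches only the enone C=C. It gives the (alphaR,betaS)-epoxide F4.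

Buffered fluoride (Bu4NF, AcOH, THF, 0 °C → rt) frees the phenol. The phenol opens the epoxide at the benzylic carbon, activated by the two ring B oxygens, with inversion. This gives the trans tetra-MOM dihydroflavonol F5. The conditions of step 16 then give 33.

**2. Step 16.**

What may go wrong:
- Acid-induced addition of a freshly freed phenol to the neighbouring prenyl or geranyl C=C (chroman formation).
- Epimerisation at C2 through reversible opening of ring C.
- Slow loss of the alpha-keto ketal.

The fallback sets out from 32 and comes back at 33. It keeps every phenol capped while acid is present.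

TESOTf and 2,2'-bipyridyl (CH2Cl2, 0 °C) are known to turn aryl MOM ethers directly into aryl triethylsilyl ethers without free acid. They give the tetrakis(triethylsilyl) ether with the C3 ketal still in place, F6. Pyridinium tosylate in MeOH at 0 °C removes the ketal and gives the tetrakis(triethylsilyl) ether with free 3-hydroxyl, F7. Buffered fluoride (Bu4NF, AcOH, THF, 0 °C) then gives 33.

**3. Step 14.**

What may go wrong:
- Erosion of the anti selectivity through lithium chelation by the ortho MOM ether.
- Partial retro-aldol equilibration with this electron-rich aldehyde.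

The fallback sets out from 28 as obtained (epimeric at the carbinol carbon) and comes back at 28. It sets the carbinol centre by catalyst-controlled ketone reduction instead of by the aldol transition state.

Dess-Martin periodinane (NaHCO3, CH2Cl2, 0 °C) converges the material onto the beta-keto lactone F8, in which C3 stays equatorial on the diacetal chair. Asymmetric transfer hydrogenation of the aryl ketone (RuCl(p-cymene)[(S,S)-TsDPEN], HCO2H/Et3N, rt) spares the alkenes. It should deliver the R carbinol, that is 28.

## Further compounds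

F1 | step 15 | 2-acetyl-3,5-bis(methoxymethoxy)-4-prenylphenyl N-isopropylcarbamate | CC(C)=CCc1c(OCOC)cc(OC(=O)NC(C)C)c(C(C)=O)c1OCOC
F2 | step 15 | (E)-3-[3-geranyl-2,4-bis(methoxymethoxy)phenyl]-1-[2-hydroxy-4,6-bis(methoxymethoxy)-5-prenylphenyl]prop-2-en-1-one | CC(C)=CCC/C(C)=C/Cc1c(OCOC)ccc(/C=C/C(=O)c2c(O)cc(OCOC)c(CC=C(C)C)c2OCOC)c1OCOC
F3 | step 15 | 2'-O-triisopropylsilyl ether of F2 | CC(C)=CCC/C(C)=C/Cc1c(OCOC)ccc(/C=C/C(=O)c2c(O[Si](C(C)C)(C(C)C)C(C)C)cc(OCOC)c(CC=C(C)C)c2OCOC)c1OCOC
F4 | step 15 | (alphaR,betaS)-trans-epoxide of F3 | CC(C)=CCC/C(C)=C/Cc1c(OCOC)ccc([C@@H]2O[C@H]2C(=O)c2c(O[Si](C(C)C)(C(C)C)C(C)C)cc(OCOC)c(CC=C(C)C)c2OCOC)c1OCOC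
F5 | step 15 | (2R,3R)-2-[3-geranyl-2,4-bis(methoxymethoxy)phenyl]-3-hydroxy-5,7-bis(methoxymethoxy)-6-prenylchroman-4-one | CC(C)=CCC/C(C)=C/Cc1c(OCOC)ccc([C@H]2Oc3cc(OCOC)c(CC=C(C)C)c(OCOC)c3C(=O)[C@@H]2O)c1OCOC
F6 | step 16 | 5,7,2',4'-tetrakis(triethylsilyl) ether of the target carrying the (2S)-2-methoxy-3-oxobutan-2-yl ketal on O3 | CC(C)=CCC/C(C)=C/Cc1c(O[Si](CC)(CC)CC)ccc([C@H]2Oc3cc(O[Si](CC)(CC)CC)c(CC=C(C)C)c(O[Si](CC)(CC)CC)c3C(=O)[C@@H]2O[C@](C)(OC)C(C)=O)c1O[Si](CC)(CC)CC
F7 | step 16 | 5,7,2',4'-tetrakis(triethylsilyl) ether of the target with free 3-hydroxyl | CC(C)=CCC/C(C)=C/Cc1c(O[Si](CC)(CC)CC)ccc([C@H]2Oc3cc(O[Si](CC)(CC)CC)c(CC=C(C)C)c(O[Si](CC)(CC)CC)c3C(=O)[C@@H]2O)c1O[Si](CC)(CC)CC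
F8 | step 14 | (3R,5S,6S)-3-[3-geranyl-2,4-bis(methoxymethoxy)benzoyl]-5,6-dimethoxy-5,6-dimethyl-1,4-dioxan-2-one | CC(C)=CCC/C(C)=C/Cc1c(OCOC)ccc(C(=O)[C@H]2O[C@](C)(OC)[C@@](C)(OC)OC2=O)c1OCOC
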